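The numbers of this flask are invented, and the outcome is calculated.

A decade, one power of ten of substrate, is the unit of this reply: the quick number asked for is how many decades the carrier can take off in 80 min.

    substrate + fresh carrier → product + spent carrier (k1 = 15.7 M⁻¹ min⁻¹)
    spent carrier + salt in the second phase ⇌ fresh carrier + spent salt in the second phase (K2 = 2.3, k2 = 3.49 M⁻¹ min⁻¹)
    crystals ⇌ product, rate k3*(cs3 - [product]) while solid is left; crystals form when [product] > cs3 (cs3 = 5.2 mM, k3 = 0.202 min⁻¹)
    substrate ⇌ dormant form (K4 = 0.469, k4 = 0.145 min⁻¹)

substrate 0.050 M; salt in the second phase 0.200 M; spent carrier 0.80 mM; time 80 min; volume of the second phase over the first 0.25

- amounts and yields of product count crystals too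
- in the second phase: salt in the second phase, spent salt in the second phase; everything else is in the first
- charges count per volume of the first phase; a concentration in a rate is the amount of a species over the volume of its own phase; every rate counts per litre of the first phase
- given per volume of solution although it is solid: crystals
- run time (flask): 80 min

* how much product and crystals together there is at 80 min, in percent of the substrate charged
* the change that raises the amount of product and crystals together at 80 min, in percent of the substrate charged most ("none" if none brings more than 2 percentage points) (beta / alpha / gamma / none)
* amount of product and crystals together at 80 min, in percent of the substrate charged, after beta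

In the flask, step 1 acts as a pseudo-first-order loss, with 15.7 M⁻¹ min⁻¹ times the carrier charge times two fractions. The first is the free share of substrate. Step 4 relaxes in 1.53 min, far quicker than the run, so the share not held as dormant form stays at 0.681. The second is the fresh share of carrier. Spent carrier is renewed at 2.79 min⁻¹, with the salt counted in its own phase, and fresh carrier is used at 0.534 min⁻¹. Both are quick against the run, so the fresh share holds at 0.839. Multiplied by the time and divided by 2.3, these give 0.250, the decade count: the powers of ten by which substrate and dormant form together fall in the run. That count leaves a product share of 43.7%. Doubling the salt lifts the fresh share to 0.913 and the flask's product share to 46.4%, a gain of 2.7 percentage points, which is above the 2 points bar. Step 3 stands in neither fraction, so beta and gamma leave this reckoning at 43.7%.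

The forecast that came with the request stood at 44%, within 41% to 47%, with 44% after beta and alpha as best, on the ground that “crystallisation only splits product between solution and solid”.

The simulation gives 43.8%, 43.8% after beta, and alpha as best with 2.9 points, against 0 points for beta and 0 points for gamma. The flask's answer moves by 5 points at a spent carrier charge of 0.681 mM or 0.930 mM, and a move of that size lies outside the forecast's range. The neighbouring flask holds 0.013 M of substrate, with all other charges and the time as in the recipe, so fresh carrier is used at 0.139 min⁻¹, the fresh share is 0.953, and its decade count is 0.283, which gives 47.8%. The run of that neighbouring flask gives 47.9%, with fresh carrier at 95.9% of the carrier charged.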